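The seven-membered ring (dibenzo[a,d][7]annulene numbering) is cut into a four-carbon unit, the benzylic methines C5 and C10 on neighbouring carbons of catechol ring B, and a three-carbon unit, methylene C11 with ring carbons C11a and C4a of phenol ring C. The key step joins them in one flask as a tethered formal (4+3) annulation: an arylacetate on the C5 oxygen delivers its enol carbon C11 to a C10 benzhydryl cation, then leaves C5 as carboxylate so that C4a closes on C5. It exploits the para-oxygen stabilisation of both benzylic cations on ring B and relays the C5 carbinol configuration to C10 and back. The precursor is a chloro ester made from a phthalan.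

Key step: step 6

Labels: ring A = resorcinol ring of the dihydrophenanthrene, ring B = fused catechol ring, ring C = monophenol ring, ring D = pendant catechol ring; C5 = methine shared by the six- and seven-membered rings, C10 = methine bearing ring D, C11 = methylene next to ring C.

Remark: the benzhydryl carbon carrying OH, O or Cl in 9, 10, 13 and 14 and the carboxyl-bearing carbon in 15, 16 and 17 arise as epimer mixtures; both are later ionised or decarboxylated, so the SMILES carry no descriptor at these carbons.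

Step 1
Reactants: 1 isovanillin (3-hydroxy-4-methoxybenzaldehyde)
Product: 2 5-formyl-2-methoxyphenyl 4-methylbenzenesulfonate
Conditions: TsCl (1.1 equiv), Et3N, DMAP (cat.), CH2Cl2, 0 °C to rt
Reagents that add atoms: 4-methylbenzenesulfonyl chloride, Cc1ccc(S(=O)(=O)Cl)cc1
Why: O-Sulfonylation of a phenol is routine, and the sulfonate later makes the ring-D oxygen meta to the attachment point electron-poor, so ring D cannot compete in the cationic ring closures, while surviving the organolithium, Lewis acid and palladium steps.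

Step 2
Reactants: 3 2-bromo-4,5-dimethoxybenzonitrile; 4 3,5-dimethoxybenzylmagnesium chloride
Product: 6 1-(2-bromo-4,5-dimethoxyphenyl)-2-(3,5-dimethoxyphenyl)ethan-1-one, via N-chloromagnesio ketimine 5 (not isolated)
Conditions: 4 (1.3 equiv, THF solution), THF, 0 to 40 °C; then 2 M HCl, rt
Reagents that add atoms: water, O
Why: Grignard addition to a nitrile stops at the ketimine salt, so hydrolysis should give the benzyl aryl ketone without over-addition, and the aryl bromide does not exchange with a benzylic Grignard reagent.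

Step 3
Reactants: 6 1-(2-bromo-4,5-dimethoxyphenyl)-2-(3,5-dimethoxyphenyl)ethan-1-one
Product: 7 (1S)-1-(2-bromo-4,5-dimethoxyphenyl)-2-(3,5-dimethoxyphenyl)ethan-1-ol
Conditions: (R)-2-methyl-CBS-oxazaborolidine (15 mol%), BH3·SMe2 (0.8 equiv), THF, −20 °C; MeOH
Reagents that add atoms: none
Why: Corey–Bakshi–Shibata reduction, in which the aryl group acts as the large and the benzylic methylene as the small substituent, so the (R)-catalyst should give the (S)-carbinol in the same sense as acetophenone gives (S)-1-phenylethanol.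

Step 4
Reactants: 7 (1S)-1-(2-bromo-4,5-dimethoxyphenyl)-2-(3,5-dimethoxyphenyl)ethan-1-ol; 2 5-formyl-2-methoxyphenyl 4-methylbenzenesulfonate
Product: 10 (1S)-1-(3,5-dimethoxybenzyl)-5,6-dimethoxy-3-[4-methoxy-3-(tosyloxy)phenyl]-1,3-dihydro-2-benzofuran, via aryllithium alkoxide 8 (not isolated), via diol 9 (not isolated)
Conditions: n-BuLi (2.1 equiv), THF, −78 °C; then 2 (1.1 equiv), −78 °C; aq. NH4Cl; crude diol, camphorsulfonic acid (5 mol%), 4 Å sieves, CH2Cl2, 0 °C
Reagents that add atoms: none
Why: Deprotonation then bromine–lithium exchange gives an aryllithium that should add to the aldehyde far faster than it attacks the sulfonate, and catalytic acid ionises only the doubly para-oxygenated benzhydrol, which the neighbouring hydroxyl captures (SN1 cycloetherification) without touching the (S)-carbinol centre.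

Step 5
Reactants: 10 (1S)-1-(3,5-dimethoxybenzyl)-5,6-dimethoxy-3-[4-methoxy-3-(tosyloxy)phenyl]-1,3-dihydro-2-benzofuran; 11 (3-bromo-5-methoxyphenyl)acetic acid
Product: 13 (1S)-1-{2-[chloro(4-methoxy-3-tosyloxyphenyl)methyl]-4,5-dimethoxyphenyl}-2-(3,5-dimethoxyphenyl)ethyl (3-bromo-5-methoxyphenyl)acetate, via acid chloride 12 (not isolated)
Conditions: 11, (COCl)2 (1.2 equiv), DMF (cat.), CH2Cl2, 0 °C to rt, evaporate; then 10, ZnCl2 (10 mol%), CH2Cl2, −30 to 0 °C; used crude
Reagents that add atoms: oxalyl chloride, ClC(=O)C(=O)Cl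
Why: Lewis acid-catalysed acylative cleavage of a benzylic ether by an acyl chloride, in which the ring oxygen is acylated and the C–O bond to the better-stabilised benzhydryl carbon breaks with chloride capture, so the arylacetate ends on the carbinol oxygen with its configuration intact and the benzhydryl carbon gains a leaving group.

Step 6
Reactants: 13 (1S)-1-{2-[chloro(4-methoxy-3-tosyloxyphenyl)methyl]-4,5-dimethoxyphenyl}-2-(3,5-dimethoxyphenyl)ethyl (3-bromo-5-methoxyphenyl)acetate
Product: 16 (5S,10R)-4-bromo-5-(3,5-dimethoxybenzyl)-2,7,8-trimethoxy-10-[4-methoxy-3-(tosyloxy)phenyl]-10,11-dihydro-5H-dibenzo[a,d][7]annulene-11-carboxylic acid, via silyl ketene acetal 14 (not isolated), via lactone 15 (not isolated)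
Conditions: Me3SiCl (3 equiv), LiN(SiMe3)2 (1.2 equiv), THF, −78 °C; filter under argon, evaporate, CH2Cl2; AgOSO2CF3 (1.2 equiv), −78 to 0 °C (both C–C bonds form in this stage); aq. NaHCO3, then dilute HCl
Reagents that add atoms: none
Why: Silver triflate strips chloride from C10 of silyl ketene acetal 14, the benzhydryl cation is taken by the tethered ketene acetal carbon C11 to give lactone 15 and Me3SiOSO2CF3, and this Lewis acid then ionises the para-methoxybenzylic lactone C5–O bond so that ring C attacks the C5 cation through C4a, the carbon para to its methoxy group, giving 16 after loss of a proton. The closest known reaction types are the Mukaiyama-type SN1 alkylation of silyl ketene acetals by benzhydryl cations and the Friedel–Crafts alkylation of arenes by benzylic esters or lactones, which together amount to a tethered formal (4+3) annulation. The first closure makes the seven-membered lactone with the enol double bond inside the new ring (enol-endo capture of a cation exocyclic to ring B), and the second makes the seven-membered carbocycle by attack of the arene carbon ortho to the C11 side chain (arene-endo). C10 is controlled by the carbinol centre: allylic 1,3-strain keeps H-5 and H-10 in the plane of ring B facing each other with ring D pointing outward, and the ester tether can reach only the face on which the C5 oxygen stands, so the (S)-ester should give (10R). C5 is then set again by C10: the C5 cation holds H-5 inside and the benzyl group outside, and ring C, held by the C10–C11 bond, adds to the face the carboxylate has just left, which should give (5S) with H-5 and H-10 cis (net retention at C5), while C11 forms as an epimer mixture that step 7 erases. The step needs C10 to ionise before the ester (two para-oxygenated aryl groups against one), the ketene acetal to outrun the dimethoxybenzyl ring (secured by its far higher nucleophilicity), and ring C to outrun ring D in the second closure, which the tosylate secures by deactivating the ring-D positions ortho to C10, while the ring-C methoxy group directs attack to its para carbon.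

Step 7
Reactants: 16 (5S,10R)-4-bromo-5-(3,5-dimethoxybenzyl)-2,7,8-trimethoxy-10-[4-methoxy-3-(tosyloxy)phenyl]-10,11-dihydro-5H-dibenzo[a,d][7]annulene-11-carboxylic acid
Product: 18 (5S,10R)-4-bromo-5-(3,5-dimethoxybenzyl)-2,7,8-trimethoxy-10-[4-methoxy-3-(tosyloxy)phenyl]-10,11-dihydro-5H-dibenzo[a,d][7]annulene, via thiohydroxamate ester 17 (not isolated)
Conditions: 2-mercaptopyridine N-oxide (1.2 equiv), DCC (1.2 equiv), DMAP (cat.), CH2Cl2, 0 °C, dark; then t-BuSH (10 equiv), visible light (tungsten lamp), rt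
Reagents that add atoms: none
Why: Barton reductive decarboxylation, in which the thiohydroxamate ester fragments under light to carbon dioxide and the C11 benzylic radical that takes hydrogen from the thiol, so both C11 epimers converge and the aryl bromide, the sulfonate and the C5 and C10 centres stay untouched.

Step 8
Reactants: 18 (5S,10R)-4-bromo-5-(3,5-dimethoxybenzyl)-2,7,8-trimethoxy-10-[4-methoxy-3-(tosyloxy)phenyl]-10,11-dihydro-5H-dibenzo[a,d][7]annulene
Product: 19 pentacyclic hexamethyl ether tosylate (target skeleton; OMe on all ring-A, ring-B and ring-C oxygens, ring D with OMe para and OTs meta to C10)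
Conditions: Pd(OAc)2 (10 mol%), PCy3·HBF4 (20 mol%), K2CO3 (2 equiv), t-BuCO2H (30 mol%), DMA, 120 °C
Reagents that add atoms: none
Why: Palladium-catalysed intramolecular direct arylation by concerted metalation–deprotonation, in which after oxidative addition at the ring-C bromide only the two equivalent ring-A C–H bonds ortho to the benzylic methylene can be reached in a six-membered closure, because the folded seven-membered ring keeps the ring-B C–H out of range.

Step 9
Reactants: 19 pentacyclic hexamethyl ether tosylate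
Product: 20 pentacyclic hexamethyl ether with free ring-D hydroxyl
Conditions: KOH (5 equiv), MeOH/THF/H2O, 65 °C; then dilute HCl
Reagents that add atoms: none
Why: Hydrolysis of the aryl sulfonate ester by attack of hydroxide at sulfur should free the phenol, while aryl methyl ethers and the non-acidic benzylic methines are inert to hydroxide.

Step 10
Reactants: 20 pentacyclic hexamethyl ether with free ring-D hydroxyl
Product: 21 CNP0306974.2
Conditions: BBr3 (12 equiv), CH2Cl2, −78 °C to rt; MeOH, then water, under argon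
Reagents that add atoms: none
Why: Boron tribromide demethylation (Lewis acid-assisted SN2 at methyl) should cleave all six aryl methyl ethers at low temperature, conditions under which the benzylic C–H stereocentres have no pathway to epimerise.

Compound list
1 | isovanillin (3-hydroxy-4-methoxybenzaldehyde) | COc1ccc(C=O)cc1O | starting material
2 | 5-formyl-2-methoxyphenyl 4-methylbenzenesulfonate | COc1ccc(C=O)cc1OS(=O)(=O)c1ccc(C)cc1 | intermediate
3 | 2-bromo-4,5-dimethoxybenzonitrile | N#Cc1cc(OC)c(OC)cc1Br | starting material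
4 | 3,5-dimethoxybenzylmagnesium chloride (THF solution) | COc1cc(C[Mg]Cl)cc(OC)c1 | starting material
5 | N-chloromagnesio ketimine of 6 | COc1cc(CC(=N[Mg]Cl)c2cc(OC)c(OC)cc2Br)cc(OC)c1 | intermediate
6 | 1-(2-bromo-4,5-dimethoxyphenyl)-2-(3,5-dimethoxyphenyl)ethan-1-one | COc1cc(CC(=O)c2cc(OC)c(OC)cc2Br)cc(OC)c1 | intermediate
7 | (1S)-1-(2-bromo-4,5-dimethoxyphenyl)-2-(3,5-dimethoxyphenyl)ethan-1-ol | COc1cc(C[C@H](O)c2cc(OC)c(OC)cc2Br)cc(OC)c1 | intermediate
8 | aryllithium alkoxide: O-lithio alkoxide of 7 with lithium in place of bromine | COc1cc(C[C@H](O[Li])c2cc(OC)c(OC)cc2[Li])cc(OC)c1 | intermediate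
9 | (1S)-1-{2-[hydroxy(4-methoxy-3-tosyloxyphenyl)methyl]-4,5-dimethoxyphenyl}-2-(3,5-dimethoxyphenyl)ethan-1-ol, benzhydrol carbon as epimer mixture | COc1cc(C[C@H](O)c2cc(OC)c(OC)cc2C(O)c2ccc(OC)c(OS(=O)(=O)c3ccc(C)cc3)c2)cc(OC)c1 | intermediate
10 | (1S)-1-(3,5-dimethoxybenzyl)-5,6-dimethoxy-3-[4-methoxy-3-(tosyloxy)phenyl]-1,3-dihydro-2-benzofuran, C3 epimers | COc1cc(C[C@@H]2OC(c3ccc(OC)c(OS(=O)(=O)c4ccc(C)cc4)c3)c3cc(OC)c(OC)cc32)cc(OC)c1 | intermediate
11 | (3-bromo-5-methoxyphenyl)acetic acid | COc1cc(Br)cc(CC(=O)O)c1 | starting material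
12 | (3-bromo-5-methoxyphenyl)acetyl chloride | COc1cc(Br)cc(CC(=O)Cl)c1 | intermediate
13 | (1S)-1-{2-[chloro(4-methoxy-3-tosyloxyphenyl)methyl]-4,5-dimethoxyphenyl}-2-(3,5-dimethoxyphenyl)ethyl (3-bromo-5-methoxyphenyl)acetate, CHCl epimers | COc1cc(Br)cc(CC(=O)O[C@@H](Cc2cc(OC)cc(OC)c2)c2cc(OC)c(OC)cc2C(Cl)c2ccc(OC)c(OS(=O)(=O)c3ccc(C)cc3)c2)c1 | intermediate
14 | trimethylsilyl ketene acetal of 13 (double-bond isomers) | COc1cc(Br)cc(C=C(O[Si](C)(C)C)O[C@@H](Cc2cc(OC)cc(OC)c2)c2cc(OC)c(OC)cc2C(Cl)c2ccc(OC)c(OS(=O)(=O)c3ccc(C)cc3)c2)c1 | intermediate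
15 | (1S,5R)-4-(3-bromo-5-methoxyphenyl)-1-(3,5-dimethoxybenzyl)-7,8-dimethoxy-5-[4-methoxy-3-(tosyloxy)phenyl]-4,5-dihydro-1H-2-benzoxepin-3-one, C4 epimers | O=C1O[C@@H](Cc2cc(OC)cc(OC)c2)c2cc(OC)c(OC)cc2[C@@H](c2ccc(OC)c(OS(=O)(=O)c3ccc(C)cc3)c2)C1c1cc(Br)cc(OC)c1 | intermediate
16 | (5S,10R)-4-bromo-5-(3,5-dimethoxybenzyl)-2,7,8-trimethoxy-10-[4-methoxy-3-(tosyloxy)phenyl]-10,11-dihydro-5H-dibenzo[a,d][7]annulene-11-carboxylic acid, C11 epimers | COc1cc(OC)cc(C[C@H]2c3cc(OC)c(OC)cc3[C@@H](c3ccc(OC)c(OS(=O)(=O)c4ccc(C)cc4)c3)C(C(=O)O)c3cc(OC)cc(Br)c32)c1 | intermediate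
17 | thiohydroxamate (2-thioxopyridin-1-yl) ester of 16 | COc1cc(OC)cc(C[C@H]2c3cc(OC)c(OC)cc3[C@@H](c3ccc(OC)c(OS(=O)(=O)c4ccc(C)cc4)c3)C(C(=O)On3ccccc3=S)c3cc(OC)cc(Br)c32)c1 | intermediate
18 | (5S,10R)-4-bromo-5-(3,5-dimethoxybenzyl)-2,7,8-trimethoxy-10-[4-methoxy-3-(tosyloxy)phenyl]-10,11-dihydro-5H-dibenzo[a,d][7]annulene | COc1cc(OC)cc(C[C@H]2c3cc(OC)c(OC)cc3[C@@H](c3ccc(OC)c(OS(=O)(=O)c4ccc(C)cc4)c3)Cc3cc(OC)cc(Br)c32)c1 | intermediate
19 | pentacyclic hexamethyl ether tosylate: target skeleton, (S) at C5 and (R) at C10, OMe on the two ring-A, two ring-B and the ring-C oxygens, ring D with OMe para and OTs meta to C10 | COc1cc(OC)c2c(c1)C[C@H]1c3cc(OC)c(OC)cc3[C@@H](c3ccc(OC)c(OS(=O)(=O)c4ccc(C)cc4)c3)Cc3cc(OC)cc-2c31 | intermediate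
20 | the same pentacycle with the ring-D meta oxygen as free hydroxyl | COc1cc(OC)c2c(c1)C[C@H]1c3cc(OC)c(OC)cc3[C@@H](c3ccc(OC)c(O)c3)Cc3cc(OC)cc-2c31 | intermediate
21 | CNP0306974.2, heptaphenol with (S) at C5 and (R) at C10 | Oc1cc(O)c2c(c1)C[C@H]1c3cc(O)c(O)cc3[C@@H](c3ccc(O)c(O)c3)Cc3cc(O)cc-2c31 | target

Total step count: 10. Longest linear sequence: 9 steps (steps 2 to 10, from 3).

Steps most likely to fail

Step 6. What may go wrong: the second ring closure may stall or go astray, because the attacking ring-C carbon lies between the side chain and bromine. Attack at the other ortho carbon (between side chain and methoxy) or proton loss from the C5 cation to a stilbene would divert material, and any leak in the tether-controlled first closure would lower the enantiomeric purity. The fallback sets out from 10 and comes back at 19. Phthalan 10 is opened as in step 5 with commercial (3-methoxyphenyl)acetyl chloride to the bromine-free chloro ester F1. The one-flask sequence of step 6 then passes through silyl ketene acetal F2 and lactone F3, closes ring C at its unhindered carbon para to methoxy and should give acid F4. Barton decarboxylation through thiohydroxamate ester F5 gives tetracycle F6. N-Bromosuccinimide (MeCN, 0 °C) should brominate the most electron-rich ring, ring A, ortho to its methylene to give bromide F7. The palladium-catalysed direct arylation of step 8, now from ring A onto the ring-C C–H next to C4a, closes the biaryl bond and gives 19.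

Step 5. What may go wrong: Friedel–Crafts acylation of the dimethoxybenzyl ring by the acyl chloride–ZnCl2 pair, or repeated ionisation of the labile benzhydryl chloride until ring A captures it. The fallback sets out from 7 and comes back at 15, which closes to 16 in the same flask. Alcohol 7 is silylated (t-BuMe2SiCl, imidazole, DMF) to silyl ether F8. Bromine–lithium exchange (n-BuLi, THF, −78 °C) and addition to aldehyde 2 give benzhydrol F9, which is O-methylated (NaH, MeI, THF) to methyl ether F10. Fluoride (Bu4NF, THF, 0 °C) removes the silyl group to give alcohol F11, and Steglich esterification with acid 11 (DCC, DMAP) gives methyl ether ester F12. Step 6 is then run with Me3SiOSO2CF3 in place of the silver salt, which ionises the benzhydryl methyl ether of ketene acetal F13 and leads to 15.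

Step 8. What may go wrong: slow C–H palladation at the crowded ring-A carbon between methoxy and methylene, so that hydrodebromination takes over. The fallback sets out from 18 and comes back at 19. Ring A of 18 is brominated ortho to its methylene with N-bromosuccinimide (MeCN, 0 °C) to dibromide F14, and the two aryl bromides are joined by an intramolecular reductive Ullmann-type coupling with Ni(cod)2 and 2,2'-bipyridine (zerovalent nickel, DMF, 60 °C) to give 19.

Further compounds
F1 | step 6 | (1S)-1-{2-[chloro(4-methoxy-3-tosyloxyphenyl)methyl]-4,5-dimethoxyphenyl}-2-(3,5-dimethoxyphenyl)ethyl (3-methoxyphenyl)acetate | COc1cccc(CC(=O)O[C@@H](Cc2cc(OC)cc(OC)c2)c2cc(OC)c(OC)cc2C(Cl)c2ccc(OC)c(OS(=O)(=O)c3ccc(C)cc3)c2)c1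
F2 | step 6 | trimethylsilyl ketene acetal of F1 | COc1cccc(C=C(O[Si](C)(C)C)O[C@@H](Cc2cc(OC)cc(OC)c2)c2cc(OC)c(OC)cc2C(Cl)c2ccc(OC)c(OS(=O)(=O)c3ccc(C)cc3)c2)c1
F3 | step 6 | bromine-free lactone, analogue of 15 | O=C1O[C@@H](Cc2cc(OC)cc(OC)c2)c2cc(OC)c(OC)cc2[C@@H](c2ccc(OC)c(OS(=O)(=O)c3ccc(C)cc3)c2)C1c1cccc(OC)c1
F4 | step 6 | bromine-free acid, analogue of 16 | COc1cc(OC)cc(C[C@H]2c3cc(OC)c(OC)cc3[C@@H](c3ccc(OC)c(OS(=O)(=O)c4ccc(C)cc4)c3)C(C(=O)O)c3cc(OC)ccc32)c1
F5 | step 6 | thiohydroxamate ester of F4 | COc1cc(OC)cc(C[C@H]2c3cc(OC)c(OC)cc3[C@@H](c3ccc(OC)c(OS(=O)(=O)c4ccc(C)cc4)c3)C(C(=O)On3ccccc3=S)c3cc(OC)ccc32)c1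
F6 | step 6 | bromine-free tetracycle, analogue of 18 | COc1cc(OC)cc(C[C@H]2c3cc(OC)c(OC)cc3[C@@H](c3ccc(OC)c(OS(=O)(=O)c4ccc(C)cc4)c3)Cc3cc(OC)ccc32)c1
F7 | step 6 | ring-A bromide of F6 (bromine ortho to the benzylic methylene) | COc1cc(OC)c(Br)c(C[C@H]2c3cc(OC)c(OC)cc3[C@@H](c3ccc(OC)c(OS(=O)(=O)c4ccc(C)cc4)c3)Cc3cc(OC)ccc32)c1
F8 | step 5 | tert-butyldimethylsilyl ether of 7 | COc1cc(C[C@H](O[Si](C)(C)C(C)(C)C)c2cc(OC)c(OC)cc2Br)cc(OC)c1
F9 | step 5 | silyl ether benzhydrol (epimers at the benzhydrol carbon) | COc1cc(C[C@H](O[Si](C)(C)C(C)(C)C)c2cc(OC)c(OC)cc2C(O)c2ccc(OC)c(OS(=O)(=O)c3ccc(C)cc3)c2)cc(OC)c1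
F10 | step 5 | silyl ether benzhydryl methyl ether | COc1cc(C[C@H](O[Si](C)(C)C(C)(C)C)c2cc(OC)c(OC)cc2C(OC)c2ccc(OC)c(OS(=O)(=O)c3ccc(C)cc3)c2)cc(OC)c1
F11 | step 5 | (S)-alcohol with benzhydryl methyl ether | COc1cc(C[C@H](O)c2cc(OC)c(OC)cc2C(OC)c2ccc(OC)c(OS(=O)(=O)c3ccc(C)cc3)c2)cc(OC)c1
F12 | step 5 | methyl ether analogue of 13 | COc1cc(Br)cc(CC(=O)O[C@@H](Cc2cc(OC)cc(OC)c2)c2cc(OC)c(OC)cc2C(OC)c2ccc(OC)c(OS(=O)(=O)c3ccc(C)cc3)c2)c1
F13 | step 5 | trimethylsilyl ketene acetal of F12 | COc1cc(Br)cc(C=C(O[Si](C)(C)C)O[C@@H](Cc2cc(OC)cc(OC)c2)c2cc(OC)c(OC)cc2C(OC)c2ccc(OC)c(OS(=O)(=O)c3ccc(C)cc3)c2)c1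
F14 | step 8 | dibromide: 18 with a second bromine on ring A ortho to the benzylic methylene | COc1cc(OC)c(Br)c(C[C@H]2c3cc(OC)c(OC)cc3[C@@H](c3ccc(OC)c(OS(=O)(=O)c4ccc(C)cc4)c3)Cc3cc(OC)cc(Br)c32)c1
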